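**Retrosynthetic overview**
1. Ring B (ten-membered) is closed last at C2–C3 by an intramolecular CrCl2/NiCl2 coupling of a C2 aldehyde with a Z,Z-dienyl iodide; the 13,14-epoxide is set just before by C2–OH-directed epoxidation.
2. Ring C (lactone) comes from a SmI2 Reformatsky-type closure of a C7 2,2-dichloropropanoate onto a C8 ketone (C8 by ring closure, C17 by enolate protonation).
3. C7–C8–C9 is built on a 1,3-dithiane linchpin: Felkin addition to a ring-A C9 aldehyde, then acylation with a dienyl Weinreb amide and CBS reduction.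
4. Ring A: benzoic acid → Birch reductive methylation (C1 quaternary carbon) → prochiral 4,4-disubstituted cyclohexadienone → rhodium/(S)-BINAP desymmetrising 1,4-vinylation (key step, sets C1 and C10).
5. Ring order: A (dearomatised arene) → C → B.

Assumption: the SMILES is read as 1R,2R,7R,8R,9S,10R,11S,12S,13R,14S,17R with 3Z and C4/C7 cis on C5=C6; briarane numbers C1–C20 are used throughout, β is the face of ring A carrying the C1 methyl, and anions made in situ from a numbered compound are not numbered separately.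

**Step 1**
Reactants: 1 benzoic acid; 2 iodomethane
Product: 3 1-methylcyclohexa-2,5-diene-1-carboxylic acid
Conditions: Li, NH3(l), THF, −78 °C; then MeI; HCl work-up
Reagents that add atoms: iodomethane, CI
Why: Birch reductive alkylation breaks the aromaticity of benzoic acid and C-methylates the carboxylate dienolate at the ipso carbon, creating the future C1 quaternary carbon in a mirror-symmetric 1,4-diene.

**Step 2**
Reactants: 3 1-methylcyclohexa-2,5-diene-1-carboxylic acid
Product: 4 (1-methylcyclohexa-2,5-dien-1-yl)methanol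
Conditions: LiAlH4, THF, 0 °C → rt
Reagents that add atoms: none
Why: Hydride reduction of the acid gives the neopentyl alcohol (future C2); the isolated alkenes are inert.

**Step 3**
Reactants: 4 (1-methylcyclohexa-2,5-dien-1-yl)methanol; 5 tert-butyldimethylsilyl chloride
Product: 6 tert-butyldimethyl[(1-methylcyclohexa-2,5-dien-1-yl)methoxy]silane
Conditions: TBSCl, imidazole, DMF, rt
Reagents that add atoms: tert-butyldimethylsilyl chloride, CC(C)(C)[Si](C)(C)Cl
Why: Standard silylation; the bulky CH2OTBS group later shields one face of the dienone.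

**Step 4**
Reactants: 6 silyl ether; 7 tert-butyl hydroperoxide
Product: 8 4-{[(tert-butyldimethylsilyl)oxy]methyl}-4-methylcyclohexa-2,5-dien-1-one
Conditions: Rh2(cap)4 (1 mol %), t-BuOOH, K2CO3, CH2Cl2, rt
Reagents that add atoms: tert-butyl hydroperoxide, CC(C)(C)OO
Why: Allylic oxidation (tert-butylperoxy radical chain) of the only doubly allylic CH2 gives the prochiral cross-conjugated dienone.

**Step 5**
Reactants: 8 prochiral dienone; 9 potassium vinyltrifluoroborate
Product: 10 (4R,5S)-4-{[(tert-butyldimethylsilyl)oxy]methyl}-4-methyl-5-vinylcyclohex-2-en-1-one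
Conditions: [Rh(cod)2]BF4 (5 mol %), (S)-BINAP, toluene/H2O 10:1, 100 °C
Reagents that add atoms: potassium vinyltrifluoroborate, C=C[B-](F)(F)F.[K+]
Why: Proposed new method: Hayashi–Miyaura 1,4-addition in which the rhodium–vinyl species adds to one enantiotopic enone arm (chosen by (S)-BINAP, sense assigned by analogy with 2-cyclohexenone) on the face anti to CH2OTBS, setting C1 and C10 together; the closest known reactions are rhodium/BINAP additions of potassium alkenyltrifluoroborates to cyclohexenone and rhodium-catalysed arylative desymmetrisation of 4,4-disubstituted cyclohexadienones.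

**Step 6**
Reactants: 10 vinyl enone; 2 iodomethane
Product: 11 6-methyl derivative of 10 with methyl trans to vinyl (11α-methyl)
Conditions: LiN(i-Pr)2, THF, −78 °C; MeI
Reagents that add atoms: iodomethane, CI
Why: Enolate alkylation at the only enolisable position (C11) occurs anti to the adjacent C10 vinyl group, giving the trans isomer that is corrected in step 7.

**Step 7**
Reactants: 11 trans-methyl enone
Product: 13 ring-A allylic alcohol (12β-OH, 11β-methyl, 10β-vinyl, 1β-methyl, 1α-CH2OTBS, C13=C14), via cis-methyl enone 12 (not isolated)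
Conditions: LiN(i-Pr)2, THF, −78 °C; 2,6-di-tert-butyl-4-methylphenol, −78 °C; then i-Bu2AlH, −78 °C
Reagents that add atoms: none
Why: Kinetic C-protonation of the enolate by the bulky phenol anti to the C10 vinyl group gives the cis (11β) methyl, and immediate 1,2-reduction by i-Bu2AlH from the α face (anti to the pseudo-axial vinyl group) sets 12β-OH and locks C11.

**Step 8**
Reactants: 13 allylic alcohol; 14 sodium periodate
Product: 15 ring-A C9 aldehyde (in equilibrium with its C9–O–C12 bridged lactol)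
Conditions: OsO4 (2 mol %), NaIO4, 2,6-lutidine, dioxane/H2O, rt
Reagents that add atoms: sodium periodate, [Na+].[O-]I(=O)(=O)=O
Why: Lemieux–Johnson cleavage; OsO4 selects the monosubstituted vinyl group over the ring alkene flanked by the C1 quaternary carbon.

**Step 9**
Reactants: 15 C9 aldehyde; 16 1,3-dithiane
Product: 17 (9S)-dithianyl diol
Conditions: 1,3-dithiane (2.6 equiv), n-BuLi (2.5 equiv), THF, −30 °C; then 15, −78 °C
Reagents that add atoms: 1,3-dithiane, C1CSCSC1
Why: Corey–Seebach addition; Felkin–Anh attack anti to the C1 quaternary carbon gives 9S, and the second equivalent of anion covers the free 12-OH/lactol.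

**Step 10**
Reactants: 18 prop-2-yn-1-ol; 19 tert-butyldiphenylsilyl chloride
Product: 20 tert-butyldiphenyl(prop-2-yn-1-yloxy)silane
Conditions: TBDPSCl, imidazole, CH2Cl2, rt
Reagents that add atoms: tert-butyldiphenylsilyl chloride, CC(C)(C)[Si](Cl)(c1ccccc1)c1ccccc1
Why: Standard silylation of the future C16 oxygen with a group that outlasts the TBS ether.

**Step 11**
Reactants: 20 silyl propargyl ether; 21 N-methoxy-N-methylcarbamoyl chloride
Product: 22 4-[(tert-butyldiphenylsilyl)oxy]-N-methoxy-N-methylbut-2-ynamide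
Conditions: n-BuLi, THF, −78 °C; ClC(O)N(OMe)Me
Reagents that add atoms: N-methoxy-N-methylcarbamoyl chloride, CON(C)C(Cl)=O
Why: Acylation of the lithium acetylide gives the Weinreb ynamide (C7 carbonyl, C6, C5, C16).

**Step 12**
Reactants: 22 ynamide; 23 sodium iodide
Product: 24 (Z)-4-[(tert-butyldiphenylsilyl)oxy]-3-iodo-N-methoxy-N-methylbut-2-enamide
Conditions: NaI, AcOH, MeCN, 60 °C
Reagents that add atoms: sodium iodide, [Na+].[I-]
Why: Conjugate hydroiodination by anti addition puts iodine cis to the carbonyl, fixing the C5=C6 geometry.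

**Step 13**
Reactants: 25 trimethyl[(tributylstannyl)ethynyl]silane
Product: 26 (Z)-tributyl[2-(trimethylsilyl)vinyl]stannane
Conditions: Cp2Zr(H)Cl, THF, rt; then H2O
Reagents that add atoms: none
Why: Syn hydrozirconation followed by protonolysis leaves tin and silicon cis.

**Step 14**
Reactants: 24 Z-iodo enamide; 26 Z-stannane
Product: 27 (2E,4Z)-3-{[(tert-butyldiphenylsilyl)oxy]methyl}-N-methoxy-N-methyl-5-(trimethylsilyl)penta-2,4-dienamide (C7 carbonyl cis to C4)
Conditions: Pd2(dba)3 (5 mol %), AsPh3, CuI, NMP, rt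
Reagents that add atoms: (Z)-tributyl[2-(trimethylsilyl)vinyl]stannane, CCCC[Sn](CCCC)(CCCC)/C=C\[Si](C)(C)C
Why: Stille coupling with retention on both partners; the terminal silane is used because a Z,Z-5-halodienone would cyclise to a pyrylium salt.

**Step 15**
Reactants: 17 dithianyl diol; 27 dienyl Weinreb amide
Product: 28 diol ketone (C8 dithiane, C7 ketone, 9S)
Conditions: n-BuLi (3.3 equiv), THF, −78 → −20 °C; then 27, −78 °C; aqueous work-up
Reagents that add atoms: dienyl Weinreb amide 27, CON(C)C(=O)/C=C(CO[Si](c1ccccc1)(c1ccccc1)C(C)(C)C)\C=C/[Si](C)(C)C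
Why: The dithiane carbanion (the two hydroxyls held as alkoxides, which also prevents β-elimination) is acylated by the Weinreb amide, whose tetrahedral chelate stops over-addition and retro-aldol cleavage.

**Step 16**
Reactants: 28 diol ketone; 29 acetic anhydride
Product: 30 9,12-diacetate
Conditions: Ac2O, pyridine, DMAP, CH2Cl2, 0 °C → rt
Reagents that add atoms: acetic anhydride, CC(=O)OC(C)=O
Why: Acylation of both secondary alcohols installs the two acetates of the target in one step and differentiates them from the later C7 hydroxyl.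

**Step 17**
Reactants: 30 diacetate ketone
Product: 31 (7R)-alcohol
Conditions: (S)-Me-CBS oxazaborolidine (1 equiv), catecholborane, toluene, −78 → −40 °C
Reagents that add atoms: none
Why: Corey–Bakshi–Shibata 1,2-reduction under reagent control, with the quaternary dithiane carbon as the large group and the Z-alkenyl as the small one, gives 7R.

**Step 18**
Reactants: 31 C7 alcohol; 32 2,2-dichloropropanoic acid
Product: 33 7-O-(2,2-dichloropropanoate)
Conditions: DCC, DMAP, CH2Cl2, 0 °C → rt
Reagents that add atoms: 2,2-dichloropropanoic acid, CC(Cl)(Cl)C(O)=O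
Why: Steglich esterification attaches C17–C19 to O7; the acid has no α-hydrogen, so no ketene pathway is open.

**Step 19**
Reactants: 33 dichloropropanoate; 34 water
Product: 35 C8 ketone
Conditions: PhI(O2CCF3)2, MeCN/H2O 9:1, 0 °C, 10 min; NaHCO3
Reagents that add atoms: water, O
Why: Oxidative dethioacetalisation unveils the C8 ketone only after O7 is acylated, so the α-hydroxy ketone cannot isomerise; 35 is used at once.

**Step 20**
Reactants: 35 C8 ketone
Product: 37 ring-C lactone (7R,8R,9S,17R), via 17-chloro lactone 36 (not isolated)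
Conditions: SmI2 (2.2 equiv), THF, −78 °C; then MeOH, SmI2 (2.5 equiv), −78 → −40 °C
Reagents that add atoms: none
Why: Proposed new method: SmI2 reduces one carbon–chlorine bond faster than the ketone and the samarium enolate closes onto C8 with C6 and C9 trans on the new ring (8R), then the second carbon–chlorine bond is reduced with MeOH present and the enolate is protonated at C17 from the face of the C8–O–Sm bond, away from C9 (17R, the epimer not reachable by direct C–C bond formation); the closest known reactions are SmI2 Reformatsky cyclisations of halo esters onto ketones and SmI2/alcohol reduction of 2-halo-3-hydroxy esters.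

**Step 21**
Reactants: 37 lactone dienylsilane; 38 N-iodosuccinimide
Product: 39 Z,Z-dienyl iodide
Conditions: N-iodosuccinimide (1.3 equiv), (CF3)2CHOH, 0 °C
Reagents that add atoms: N-iodosuccinimide, O=C1CCC(=O)N1I
Why: Ipso-iododesilylation through the β-silyl cation proceeds with retention, now that no C7 carbonyl remains to cyclise onto the halodiene.

**Step 22**
Reactants: 39 dienyl iodide
Product: 40 C2 primary alcohol
Conditions: HF·pyridine, pyridine, THF, 0 °C
Reagents that add atoms: none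
Why: The primary TBS ether is cleaved selectively; the TBDPS ether, acetates and lactone survive buffered HF.

**Step 23**
Reactants: 40 C2 alcohol; 7 tert-butyl hydroperoxide
Product: 41 13α,14α-epoxide
Conditions: VO(acac)2 (10 mol %), t-BuOOH, CH2Cl2, 0 °C → rt
Reagents that add atoms: tert-butyl hydroperoxide, CC(C)(C)OO
Why: Vanadium-catalysed hydroxyl-directed epoxidation delivers oxygen to C13=C14 syn to the homoallylic C2 hydroxyl (α face); the 12β-acetate does not direct.

**Step 24**
Reactants: 41 epoxy alcohol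
Product: 42 C2 aldehyde
Conditions: Dess–Martin periodinane, NaHCO3, CH2Cl2, rt
Reagents that add atoms: none
Why: Mild oxidation of the only primary or secondary alcohol; the aldehyde has no α-hydrogen.

**Step 25**
Reactants: 42 iodo aldehyde
Product: 43 16-O-TBDPS ether of the target (ring B closed, 2R)
Conditions: CrCl2 (10 equiv), NiCl2 (0.1 equiv), DMSO/THF 3:1, 2 mM, rt
Reagents that add atoms: none
Why: Intramolecular Nozaki–Hiyama–Kishi reaction: the dienylchromium forms with retention and adds to the C2 aldehyde, closing the ten-membered ring; the conformer with the C2–O bond on the β side, away from the epoxide oxygen, is expected to give 2R.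

**Step 26**
Reactants: 43 silyl ether
Product: 44 CNP0285414.3
Conditions: Bu4NF, AcOH (1:1), THF, 0 °C → rt
Reagents that add atoms: none
Why: Buffered fluoride removes the TBDPS group without touching the acetates, epoxide or lactone.

**Compound list**
1 | benzoic acid | OC(=O)c1ccccc1 | starting material
2 | iodomethane | CI | starting material
3 | 1-methylcyclohexa-2,5-diene-1-carboxylic acid | CC1(C(O)=O)C=CCC=C1 | intermediate
4 | (1-methylcyclohexa-2,5-dien-1-yl)methanol | CC1(CO)C=CCC=C1 | intermediate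
5 | tert-butyldimethylsilyl chloride | CC(C)(C)[Si](C)(C)Cl | starting material
6 | tert-butyldimethyl[(1-methylcyclohexa-2,5-dien-1-yl)methoxy]silane | CC1(CO[Si](C)(C)C(C)(C)C)C=CCC=C1 | intermediate
7 | tert-butyl hydroperoxide | CC(C)(C)OO | starting material
8 | 4-{[(tert-butyldimethylsilyl)oxy]methyl}-4-methylcyclohexa-2,5-dien-1-one | CC1(CO[Si](C)(C)C(C)(C)C)C=CC(=O)C=C1 | intermediate
9 | potassium vinyltrifluoroborate | C=C[B-](F)(F)F.[K+] | starting material
10 | (4R,5S)-4-{[(tert-butyldimethylsilyl)oxy]methyl}-4-methyl-5-vinylcyclohex-2-en-1-one | O=C1C[C@@H](C=C)[C@](C)(CO[Si](C)(C)C(C)(C)C)C=C1 | intermediate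
11 | 6-methyl derivative of 10, methyl trans to vinyl (11α-methyl) | O=C1[C@H](C)[C@@H](C=C)[C@](C)(CO[Si](C)(C)C(C)(C)C)C=C1 | intermediate
12 | C6 epimer of 11, methyl cis to vinyl (11β-methyl) | O=C1[C@@H](C)[C@@H](C=C)[C@](C)(CO[Si](C)(C)C(C)(C)C)C=C1 | intermediate
13 | ring-A allylic alcohol (12β-OH, 11β-methyl, 10β-vinyl, 1α-CH2OTBS) | O[C@H]1[C@@H](C)[C@@H](C=C)[C@](C)(CO[Si](C)(C)C(C)(C)C)C=C1 | intermediate
14 | sodium periodate | [Na+].[O-]I(=O)(=O)=O | starting material
15 | ring-A C9 aldehyde (10β-CHO, 12β-OH) | O[C@H]1[C@@H](C)[C@@H](C=O)[C@](C)(CO[Si](C)(C)C(C)(C)C)C=C1 | intermediate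
16 | 1,3-dithiane | C1CSCSC1 | starting material
17 | (9S)-9-hydroxy-9-(1,3-dithian-2-yl) diol | O[C@H]1[C@@H](C)[C@@H]([C@H](O)C2SCCCS2)[C@](C)(CO[Si](C)(C)C(C)(C)C)C=C1 | intermediate
18 | prop-2-yn-1-ol | C#CCO | starting material
19 | tert-butyldiphenylsilyl chloride | CC(C)(C)[Si](Cl)(c1ccccc1)c1ccccc1 | starting material
20 | tert-butyldiphenyl(prop-2-yn-1-yloxy)silane | C#CCO[Si](c1ccccc1)(c1ccccc1)C(C)(C)C | intermediate
21 | N-methoxy-N-methylcarbamoyl chloride | CON(C)C(Cl)=O | starting material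
22 | 4-[(tert-butyldiphenylsilyl)oxy]-N-methoxy-N-methylbut-2-ynamide | CON(C)C(=O)C#CCO[Si](c1ccccc1)(c1ccccc1)C(C)(C)C | intermediate
23 | sodium iodide | [Na+].[I-] | starting material
24 | (Z)-4-[(tert-butyldiphenylsilyl)oxy]-3-iodo-N-methoxy-N-methylbut-2-enamide | CON(C)C(=O)/C=C(\I)CO[Si](c1ccccc1)(c1ccccc1)C(C)(C)C | intermediate
25 | trimethyl[(tributylstannyl)ethynyl]silane | CCCC[Sn](CCCC)(CCCC)C#C[Si](C)(C)C | starting material
26 | (Z)-tributyl[2-(trimethylsilyl)vinyl]stannane | CCCC[Sn](CCCC)(CCCC)/C=C\[Si](C)(C)C | intermediate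
27 | (2E,4Z)-3-{[(tert-butyldiphenylsilyl)oxy]methyl}-N-methoxy-N-methyl-5-(trimethylsilyl)penta-2,4-dienamide | CON(C)C(=O)/C=C(CO[Si](c1ccccc1)(c1ccccc1)C(C)(C)C)\C=C/[Si](C)(C)C | intermediate
28 | diol ketone (C8 dithiane, C7 ketone, 9S) | O[C@H]1[C@@H](C)[C@@H]([C@H](O)C2(SCCCS2)C(=O)/C=C(CO[Si](c3ccccc3)(c3ccccc3)C(C)(C)C)\C=C/[Si](C)(C)C)[C@](C)(CO[Si](C)(C)C(C)(C)C)C=C1 | intermediate
29 | acetic anhydride | CC(=O)OC(C)=O | starting material
30 | 9,12-diacetate of 28 | CC(=O)O[C@H]1[C@@H](C)[C@@H]([C@H](OC(C)=O)C2(SCCCS2)C(=O)/C=C(CO[Si](c3ccccc3)(c3ccccc3)C(C)(C)C)\C=C/[Si](C)(C)C)[C@](C)(CO[Si](C)(C)C(C)(C)C)C=C1 | intermediate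
31 | (7R)-alcohol | CC(=O)O[C@H]1[C@@H](C)[C@@H]([C@H](OC(C)=O)C2(SCCCS2)[C@H](O)/C=C(CO[Si](c3ccccc3)(c3ccccc3)C(C)(C)C)\C=C/[Si](C)(C)C)[C@](C)(CO[Si](C)(C)C(C)(C)C)C=C1 | intermediate
32 | 2,2-dichloropropanoic acid | CC(Cl)(Cl)C(O)=O | starting material
33 | 7-O-(2,2-dichloropropanoate) of 31 | CC(=O)O[C@H]1[C@@H](C)[C@@H]([C@H](OC(C)=O)C2(SCCCS2)[C@H](OC(=O)C(C)(Cl)Cl)/C=C(CO[Si](c3ccccc3)(c3ccccc3)C(C)(C)C)\C=C/[Si](C)(C)C)[C@](C)(CO[Si](C)(C)C(C)(C)C)C=C1 | intermediate
34 | water | O | starting material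
35 | C8 ketone (7-O-dichloropropanoate, 9-OAc) | CC(=O)O[C@H]1[C@@H](C)[C@@H]([C@H](OC(C)=O)C(=O)[C@H](OC(=O)C(C)(Cl)Cl)/C=C(CO[Si](c2ccccc2)(c2ccccc2)C(C)(C)C)\C=C/[Si](C)(C)C)[C@](C)(CO[Si](C)(C)C(C)(C)C)C=C1 | intermediate
36 | 17-chloro lactone (ring C closed, 8R, C17 epimer mixture) | CC(=O)O[C@H]1[C@@H](C)[C@@H]([C@H](OC(C)=O)[C@]2(O)[C@@H](/C=C(CO[Si](c3ccccc3)(c3ccccc3)C(C)(C)C)\C=C/[Si](C)(C)C)OC(=O)C2(C)Cl)[C@](C)(CO[Si](C)(C)C(C)(C)C)C=C1 | intermediate
37 | ring-C lactone (7R,8R,9S,17R), dienylsilane, C2–OTBS | CC(=O)O[C@H]1[C@@H](C)[C@@H]([C@H](OC(C)=O)[C@]2(O)[C@@H](/C=C(CO[Si](c3ccccc3)(c3ccccc3)C(C)(C)C)\C=C/[Si](C)(C)C)OC(=O)[C@@H]2C)[C@](C)(CO[Si](C)(C)C(C)(C)C)C=C1 | intermediate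
38 | N-iodosuccinimide | O=C1CCC(=O)N1I | starting material
39 | Z,Z-dienyl iodide | CC(=O)O[C@H]1[C@@H](C)[C@@H]([C@H](OC(C)=O)[C@]2(O)[C@@H](/C=C(CO[Si](c3ccccc3)(c3ccccc3)C(C)(C)C)\C=C/I)OC(=O)[C@@H]2C)[C@](C)(CO[Si](C)(C)C(C)(C)C)C=C1 | intermediate
40 | C2 primary alcohol | CC(=O)O[C@H]1[C@@H](C)[C@@H]([C@H](OC(C)=O)[C@]2(O)[C@@H](/C=C(CO[Si](c3ccccc3)(c3ccccc3)C(C)(C)C)\C=C/I)OC(=O)[C@@H]2C)[C@](C)(CO)C=C1 | intermediate
41 | 13α,14α-epoxy alcohol | CC(=O)O[C@H]1[C@@H](C)[C@@H]([C@H](OC(C)=O)[C@]2(O)[C@@H](/C=C(CO[Si](c3ccccc3)(c3ccccc3)C(C)(C)C)\C=C/I)OC(=O)[C@@H]2C)[C@](C)(CO)[C@@H]2O[C@H]12 | intermediate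
42 | C2 aldehyde | CC(=O)O[C@H]1[C@@H](C)[C@@H]([C@H](OC(C)=O)[C@]2(O)[C@@H](/C=C(CO[Si](c3ccccc3)(c3ccccc3)C(C)(C)C)\C=C/I)OC(=O)[C@@H]2C)[C@](C)(C=O)[C@@H]2O[C@H]12 | intermediate
43 | 16-O-TBDPS ether of the target | CC(=O)O[C@H]1[C@@H](C)[C@H]2[C@H](OC(C)=O)[C@]3(O)[C@@H](/C=C(CO[Si](c4ccccc4)(c4ccccc4)C(C)(C)C)\C=C/[C@@H](O)[C@]2(C)[C@@H]2O[C@H]12)OC(=O)[C@@H]3C | intermediate
44 | CNP0285414.3 | CC(=O)O[C@H]1[C@@H](C)[C@H]2[C@H](OC(C)=O)[C@]3(O)[C@@H](/C=C(CO)\C=C/[C@@H](O)[C@]2(C)[C@@H]2O[C@H]12)OC(=O)[C@@H]3C | target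

**Totals**
Total steps: 26. Longest linear sequence: 21 (steps 1–9 and 15–26); the dienyl amide 27 takes steps 10–14.

**Three steps most likely to fail**

Step 5 (facial and enantiotopic selectivity of the vinylation). The fallback sets out from 8 and returns at 10. Racemic conjugate vinylation of 8 (vinylmagnesium bromide, CuBr·SMe2, Me3SiCl, THF, −78 °C, still anti to CH2OTBS) gives 10 together with its mirror image, the enantiomeric enone F1. Reduction of the pair with (R)-Me-CBS oxazaborolidine and catecholborane fixes the new carbinol by reagent control, so 10 gives allylic alcohol F2 and F1 gives the diastereomeric allylic alcohol F3. After chromatographic separation, MnO2 oxidation of F2 returns 10.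

Step 20 (protonation face at C17, or β-elimination to the butenolide). The fallback sets out from 35 and returns at 37. Only the first samarium stage is run and chloro lactone 36 is isolated. The tertiary carbon–chlorine bond is then reduced by a radical chain (Bu3SnH, AIBN, benzene, 80 °C), so C17 is set by hydrogen-atom transfer to the planar radical from the face away from C9 rather than by enolate protonation. No compound outside the list is made (none F0).

Step 25 (ring closure giving the wrong C2 configuration). The fallback sets out from 42 and returns at 43. The ring closure is run as before and the C2-epimeric macrocycle F4 (or the epimer mixture) is accepted. Dess–Martin oxidation gives the ring-B dienone F5, and reduction with (S)-Me-CBS oxazaborolidine and catecholborane (C1 quaternary carbon as the large group) sets 2R and gives 43.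

**Further compounds**
F1 | step 5 | enantiomeric enone, (4S,5R)-4-{[(tert-butyldimethylsilyl)oxy]methyl}-4-methyl-5-vinylcyclohex-2-en-1-one | O=C1C[C@H](C=C)[C@@](C)(CO[Si](C)(C)C(C)(C)C)C=C1
F2 | step 5 | allylic alcohol from 10 (reagent-set carbinol) | O[C@H]1C[C@@H](C=C)[C@](C)(CO[Si](C)(C)C(C)(C)C)C=C1
F3 | step 5 | diastereomeric allylic alcohol from F1 (same carbinol configuration) | O[C@H]1C[C@H](C=C)[C@@](C)(CO[Si](C)(C)C(C)(C)C)C=C1
F0 | step 20 | none | none
F4 | step 25 | C2-epimeric macrocycle (2S) | CC(=O)O[C@H]1[C@@H](C)[C@H]2[C@H](OC(C)=O)[C@]3(O)[C@@H](/C=C(CO[Si](c4ccccc4)(c4ccccc4)C(C)(C)C)\C=C/[C@H](O)[C@]2(C)[C@@H]2O[C@H]12)OC(=O)[C@@H]3C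
F5 | step 25 | ring-B dienone (C2 ketone) | CC(=O)O[C@H]1[C@@H](C)[C@H]2[C@H](OC(C)=O)[C@]3(O)[C@@H](/C=C(CO[Si](c4ccccc4)(c4ccccc4)C(C)(C)C)\C=C/C(=O)[C@]2(C)[C@@H]2O[C@H]12)OC(=O)[C@@H]3C
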